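Compound numbers refer to the list after the steps.

## Analysis of the target

- **Ring system.** An N-methylpiperidine and a cycloheptene share a one-carbon bridge, an 8-methyl-8-azabicyclo[4.3.1]decane in which nitrogen is flanked by two CH2 groups, each bonded to a bridgehead. The bridge carbon is also the spiro carbon of a 2-ethyl-2-hydroxytetrahydropyran (lactol). The four-carbon bridge ends in a tetrasubstituted alkene that is shared with a fused cyclopentene and conjugated with a second cyclopentene, which carries the methyl ester and closes onto the quaternary bridgehead.
- **Stereocentres.** There are four: the CH bridgehead (S) and the quaternary bridgehead (R), tied together by the bicycle; the spiro carbon (R); and the lactol carbon (R). The spiro configuration means the OCH2 arm lies over the cycloheptene bridge and the CH2CH2 arm over the piperidine. The lactol carbon can epimerise through the open hydroxy ketone and has axial OH, equatorial ethyl and the quaternary bridgehead equatorial on the pyran chair.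
- **Sensitive groups.** The lactol (a masked δ-hydroxy ethyl ketone), the cross-ring dienoate with acidic allylic hydrogens, and the tertiary amine, which is in a Mannich relation to the bridge carbon whenever that carbon is a carbonyl.
- **Difficulty.** Two adjacent fully substituted carbons (quaternary bridgehead and spiro carbon) sit inside a bridged ring, next to a strained bicyclo[3.3.0]octadiene.
- **Feature used.** Without the nitrogen bridge, the seven-membered ring is a tropone: the bridge carbon is the carbonyl carbon, the two bridgeheads are the α-carbons, and the cyclopentane-fused alkene sits at the β,γ-bond. The CH2–N(CH3)–CH2 unit is the N-methyl azomethine ylide 17. A [6+3] union of tropone 14 and ylide 17 makes both bridgehead–CH2 bonds and the piperidine in one step.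

## Retrosynthetic reasoning

**Lactol.** The ring C–O bond of 32 is opened to hydroxy ketone 31, which comes from silyl ether 30. Ring closure is spontaneous and reversible, so the lactol carbon needs no separate control.

**Chain.** The bond between the two chain CH2 groups is cut as an alkene: 30 comes from enone 29, and 29 from aldehyde 27 and phosphonate 28. The aldehyde carbon on the spiro carbon becomes the first chain carbon, so the chain grows away from the congested centre by olefination and conjugate reduction.

**Spiro centre.** The bond from the spiro carbon to the OCH2 carbon is cut: 27 comes from 26, and 26 from aldehyde 25 and 16. This bond joins two adjacent fully substituted carbons, so the smallest electrophile is used for it. The electrophile should approach the bridge carbon from the cycloheptene face. On that face one flank is the hydrogen-free sp2 ring-fusion carbon; the piperidine face carries two axial N–CH2 hydrogens. The carbon brought in by the electrophile must therefore be the oxygenated one. Bringing in the chain as a Michael acceptor would, by the same preference, give the spiro epimer.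

**Ester ring and masked aldehyde.** Aldehyde 25 comes from enol ether 24. The ester-bearing cyclopentene of 24 is cut at its C=C bond (aldol condensation) back to keto ester 22, which comes from alcohol 21 and silyl ether 20. The enol ether of 20 is cut at its C=C bond back to bridge ketone 19. The one-carbon homologation is placed before the aldol closure so that the dienoate never meets the ylide and the β-amino ketone is gone before alkoxide is used.

**Saturation.** 19 comes from 18 by reduction of the disubstituted alkene only.

**Key disconnection.** Both bridgehead–CH2N bonds of 18 are cut together, giving tropone 14 and ylide 17 (from 15 and 16). Three skeletal bonds, one ring and two stereocentres are formed from a flat precursor, and the silyloxy carbon next to the substituted α-carbon decides the face.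

**Tropone.** In 14 the bond between the carbonyl carbon and the unsubstituted α-CH is cut, removing that CH. This leads to cyclohexadienone 11 and then to phenol 10. The ring-fusion carbon para to the phenol oxygen takes the methoxy group that is lost again on aromatisation.

**Arm and arene.** The aryl–CH2 bond of the arm is cut: 10 comes from 9 and 8, and 8 from aryl iodide 6 and 7 by Heck coupling. The iodide 6 comes from 5. The C–I bond of 5 is made by cooperative directed lithiation of 3 at the one ring position between its two oxygen directing groups. Alcohol 3 comes from ketone 2 by asymmetric transfer hydrogenation (the only catalyst-made stereocentre), and 2 from 1.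

## Alternatives that were turned down

**Alternative 1: intramolecular B-alkyl Suzuki coupling.**
- Disconnection: the CH2–C(sp2) bond of the cycloheptene at the ring-fusion alkene.
- Forward step: in A2 the vinyl group on the piperidine CH carbon is hydroborated with a dialkylborane, and the alkylborane couples under zerovalent palladium with the cyclopentenone β-triflate to close the seven-membered ring, giving A1.
- For: the reaction type is well documented for medium rings and tolerates ester, ketal and amine. The spiro centre, the arm and the masked lactol are already in place.
- Against: A2 is a fully substituted piperidine with three contiguous stereocentres, two of them adjacent quaternary carbons, and the key step does nothing to build or control them. The coupling site is a tetrasubstituted alkenyl triflate beside a quaternary carbon, where reduction can compete.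
- Comparison: its key step is more certain than step 10. It forms one bond and no stereocentre, whereas step 10 gives two C–C bonds, a ring and two stereocentres from a tropone made in nine steps.

**Alternative 2: de Mayo photocycloaddition and retro-aldol.**
- Disconnection: the bond from the bridge carbonyl carbon to the CH bridgehead, and the ring CH2–CH2 bond.
- Forward step: irradiation of A4 makes the dione enol add [2+2] to the N-allyl alkene. The cyclobutanol opens by retro-aldol, expanding the five-membered ring to the cycloheptanedione and closing the piperidine, giving A3.
- For: a known photochemical reaction; the bicyclic core comes from a cyclopentanedione, and the existing quaternary centre fixes the CH bridgehead through the tether.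
- Against: a tertiary amine in the tether quenches the excited enol unless protonated. The two carbonyls of A4 are not equivalent, so enolisation and the straight or crossed addition mode must both fall the right way. A4 needs its own enantioselective quaternary centre. A3 still lacks both cyclopentene rings and the tetrasubstituted alkene.
- Comparison: this step is established chemistry with no periselectivity question, which step 10 cannot claim. In exchange, 18 already carries the ring-fusion alkene, the fused cyclopentane and the oxygen for the ester ring, so less work follows the key step.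

**Alternative 3: Nazarov cyclisation.**
- Disconnection: the bond between the cycloheptene CH carbon and the vinyl terminus of an acryloyl group.
- Forward step: acid converts the cycloheptenyl vinyl ketone A6 into the pentadienyl cation, which closes by 4π electrocyclisation; proton loss places the alkene at the ring fusion, giving A5.
- For: reliable, regioselective for the tetrasubstituted alkene, and A5 is close to ketone 22 of the chosen route.
- Against: an unpolarised divinyl ketone needs strong acid, and the substrate holds a basic amine β to a ketone. The ammonium ion slows cation formation, and retro-Mannich cleavage and acryloyl polymerisation threaten. A6 already contains the azabicycle with both bridgeheads, so the main ring and stereochemical problem is left to another method.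
- Comparison: more reliable as a single step. It adds one ring and no stereocentre late, whereas step 10 creates the piperidine and both bridgehead centres early and relays the stereochemistry from one catalytic reduction.

Key step: step 10

Remark on the chemistry: formaldehyde 16 means monomeric CH2O, supplied as paraformaldehyde (step 10) or formalin (step 17); the lactol carbon of the target is taken to be the thermodynamically preferred epimer and is set by equilibration.

## Route

Step 1
Reactants: 1 6-hydroxyindan-1-one
Product: 2 6-(methoxymethoxy)indan-1-one
Conditions: MeOCH2Cl, i-Pr2NEt, CH2Cl2, 0 °C to rt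
Reagents that add atoms: chloromethyl methyl ether, COCCl
Why: O-alkylation of the phenol; the methoxymethyl ether protects the phenol and serves as ortho-directing group in step 3.

Step 2
Reactants: 2 6-(methoxymethoxy)indan-1-one
Product: 3 (S)-6-(methoxymethoxy)indan-1-ol
Conditions: RuCl(p-cymene)[(S,S)-TsDPEN] (1 mol%), HCO2H–Et3N (5:2), CH2Cl2, rt
Reagents that add atoms: none
Why: Noyori asymmetric transfer hydrogenation of an aryl ketone; with the (S,S)-diamine ligand, indan-1-ones should give the (S)-alcohol, and this centre later directs the cycloaddition.

Step 3
Reactants: 3 (S)-6-(methoxymethoxy)indan-1-ol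
Product: 5 (S)-7-iodo-6-(methoxymethoxy)indan-1-ol, via dilithiated indanol 4 (not isolated)
Conditions: n-BuLi (2.3 equiv), TMEDA, Et2O, −78 to 0 °C; then I2, THF, −78 °C
Reagents that add atoms: iodine, II
Why: Directed ortho-metalation; after O-deprotonation the only ring C–H flanked by both the lithium alkoxide and the acetal oxygen (C7) should be removed cooperatively, and iodinolysis fixes the 1,2,3-pattern without touching the stereocentre.

Step 4
Reactants: 5 (S)-7-iodo-6-(methoxymethoxy)indan-1-ol
Product: 6 (S)-7-iodo-6-(methoxymethoxy)-1-(triisopropylsilyloxy)indane
Conditions: i-Pr3SiOTf, 2,6-lutidine, CH2Cl2, 0 °C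
Reagents that add atoms: triisopropylsilyl trifluoromethanesulfonate, CC(C)[Si](OS(=O)(=O)C(F)(F)F)(C(C)C)C(C)C
Why: Silylation of a hindered secondary alcohol with a silyl triflate; the triisopropylsilyl group is chosen because it survives acetal cleavage and BF3 and is the bulky group that shields one face in step 10.

Step 5
Reactants: 6 (S)-7-iodo-6-(methoxymethoxy)-1-(triisopropylsilyloxy)indane; 7 methyl acrylate
Product: 8 methyl (E)-3-[(1S)-6-(methoxymethoxy)-1-(triisopropylsilyloxy)indan-7-yl]acrylate
Conditions: Pd(OAc)2 (5 mol%), P(o-tol)3 (10 mol%), Et3N, DMF, 90 °C
Reagents that add atoms: methyl acrylate (7), C=CC(=O)OC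
Why: Mizoroki–Heck coupling; aryl iodides with two ortho substituents still undergo oxidative addition readily and the acrylate inserts with β-selectivity to the E-cinnamate.

Step 6
Reactants: 8 methyl (E)-3-[(1S)-6-(methoxymethoxy)-1-(triisopropylsilyloxy)indan-7-yl]acrylate
Product: 9 methyl 3-[(1S)-6-(methoxymethoxy)-1-(triisopropylsilyloxy)indan-7-yl]propanoate
Conditions: H2 (1 atm), Pd/C, EtOAc, rt
Reagents that add atoms: none
Why: Heterogeneous hydrogenation of the conjugated alkene; the aryl acetal and the benzylic silyl ether should be inert in neutral ethyl acetate.

Step 7
Reactants: 9 methyl 3-[(1S)-6-(methoxymethoxy)-1-(triisopropylsilyloxy)indan-7-yl]propanoate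
Product: 10 methyl 3-[(1S)-6-hydroxy-1-(triisopropylsilyloxy)indan-7-yl]propanoate
Conditions: TsOH·H2O (cat.), MeOH, rt; NaHCO3 before concentration
Reagents that add atoms: none
Why: Acid-catalysed transacetalisation; an aryl methoxymethyl ether exchanges to dimethoxymethane much faster than a secondary triisopropylsilyl ether is cleaved, and methanol keeps the arm as the open methyl ester and not the dihydrocoumarin lactone.

Step 8
Reactants: 10 methyl 3-[(1S)-6-hydroxy-1-(triisopropylsilyloxy)indan-7-yl]propanoate
Product: 11 methyl 3-[(3S)-7a-methoxy-5-oxo-3-(triisopropylsilyloxy)-2,3,5,7a-tetrahydro-1H-inden-4-yl]propanoate (both 7a epimers)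
Conditions: PhI(OAc)2, MeOH, 0 °C
Reagents that add atoms: methanol, CO
Why: Oxidative dearomatisation of a para-alkylphenol with a hypervalent iodine reagent; methanol adds at the ring-fusion carbon para to oxygen to give the p-quinol methyl ether, whose new centre is lost in step 9.

Step 9
Reactants: 11 methyl 3-[(3S)-7a-methoxy-5-oxo-3-(triisopropylsilyloxy)-2,3,5,7a-tetrahydro-1H-inden-4-yl]propanoate
Product: 14 methyl 3-[(3S)-5-oxo-3-(triisopropylsilyloxy)-1,2,3,5-tetrahydroazulen-4-yl]propanoate, via alpha-silyl ketone 12 (not isolated), via methoxy cycloheptadienone 13 (not isolated)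
Conditions: Me3SiCHN2, BF3·OEt2, CH2Cl2, −78 °C; then K2CO3, MeOH, rt
Reagents that add atoms: (trimethylsilyl)diazomethane, C[Si](C)(C)C=[N+]=[N-]
Why: Büchner–Curtius–Schlotterbeck homologation of the cross-conjugated dienone, in which the unsubstituted vinyl carbon should migrate in preference to the arm-bearing one (less hindered carbon anti to departing N2); carbonate in methanol then removes the α-silyl group and the β,γ-unsaturated ketone loses methanol by vinylogous E1cB elimination to the tropone, a known phenol-to-tropone sequence.

Step 10
Reactants: 14 methyl 3-[(3S)-5-oxo-3-(triisopropylsilyloxy)-1,2,3,5-tetrahydroazulen-4-yl]propanoate; 15 sarcosine; 16 formaldehyde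
Product: 18 [6+3] adduct: 8-methyl-8-azabicyclo[4.3.1]deca-2,4-dien-10-one whose C4=C5 bond is shared with a cyclopentene bearing (S)-OSi(i-Pr)3 on the carbon next to C5; methyl propanoate arm on bridgehead C6; C1 (R) and C6 (S); N-bridge anti to the silyloxy group, via azomethine ylide 17 (not isolated)
Conditions: sarcosine, (CH2O)n, toluene, reflux (Dean–Stark), ylide precursors added in portions
Reagents that add atoms: sarcosine (15), CNCC(=O)O; formaldehyde (16), C=O
Why: Proposed new method: condensation of sarcosine with formaldehyde and loss of CO2 from the oxazolidin-5-one gives the non-stabilised N-methyl azomethine ylide 17, a four-electron, three-atom component with two CH2 termini, which should add across the six-electron system spanning the two α-carbons of tropone 14 in a ten-electron [6+3] process; the closest known reaction type is the metal-catalysed [6+3] cycloaddition of unsubstituted tropone with ester-stabilised, iminoester-derived azomethine ylides, whereas a free non-stabilised ylide and a 2,3,4-trisubstituted tropone have not been used. The two new bonds join the ylide carbons to the unsubstituted α-CH and to the arm-bearing α-carbon, so the piperidine closes as a three-atom bridge over the carbonyl carbon, either in one suprafacial step or, more likely here, by conjugate attack of the ylide at the unhindered α-CH followed by a 6-endo-trig (enolendo) Mannich closure of the trienolate α-carbon on the tethered methyleneiminium ion. That Mannich closure creates the quaternary centre, and an unsubstituted iminium carbon is the least demanding electrophile for it. Both new stereocentres (CH bridgehead and quaternary bridgehead) are set together because the bridge must span one face of the flat ring; the face is decided by the (S)-silyloxy carbon beside the arm-bearing terminus, whose silyloxy group, pushed out of plane by allylic strain against the arm, blocks its own face, so the bridge should form anti to it. The step needs periselectivity for [6+3] over [3+2] addition across the unsubstituted α,β-bond and over O-closure ([8+3]); the O-closed N,O-acetal can reopen and the symmetric ylide removes any regiochemical question, but nothing in the substrate forbids the [3+2] mode, which is the main risk.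

Step 11
Reactants: 18 [6+3] adduct
Product: 19 8-methyl-8-azabicyclo[4.3.1]dec-4-en-10-one analogue of 18 (C2–C3 saturated; other groups and all stereocentres unchanged)
Conditions: KO2CN=NCO2K, AcOH, MeOH, 0 °C to rt
Reagents that add atoms: none
Why: Diimide reduction; concerted syn transfer of H2 should select the strained cis-disubstituted alkene, leave the tetrasubstituted alkene, ketone and ester, and cannot migrate the remaining double bond as a metal catalyst might.

Step 12
Reactants: 19 bridge ketone
Product: 20 10-(methoxymethylene) enol ether of 19 (E/Z mixture)
Conditions: [Ph3PCH2OMe]Cl, KN(SiMe3)2, THF, 0 °C; then 19, rt to 50 °C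
Reagents that add atoms: (methoxymethyl)triphenylphosphonium chloride, COC[P+](c1ccccc1)(c1ccccc1)c1ccccc1.[Cl-]
Why: Wittig olefination with the methoxymethylene ylide; the ketone on the one-carbon bridge is exposed despite its substituted neighbours, and the enol ether is a base-stable masked aldehyde that also removes the β-amino ketone before steps 13 to 15.

Step 13
Reactants: 20 enol ether silyl ether
Product: 21 allylic alcohol (silyl group removed from 20)
Conditions: Bu4NF, THF, rt to 40 °C
Reagents that add atoms: none
Why: Fluoride cleavage of the silyl ether; enol ether, ester and amine are not affected.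

Step 14
Reactants: 21 allylic alcohol
Product: 22 cyclopentenone (ketone conjugated with the ring-fusion alkene; enol ether and propanoate arm retained)
Conditions: Dess–Martin periodinane, NaHCO3, CH2Cl2, 0 °C to rt
Reagents that add atoms: none
Why: Oxidation of the secondary allylic alcohol to the enone; the bicarbonate buffer protects the enol ether from the acetic acid released.

Step 15
Reactants: 22 cyclopentenone
Product: 24 tetracyclic dienoate enol ether (ester-bearing cyclopentene closed), via aldol adduct 23 (not isolated)
Conditions: NaOMe, MeOH, 60 °C
Reagents that add atoms: none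
Why: Intramolecular aldol condensation; under reversible conditions the ester α-carbon adds 5-exo-trig to the enone carbonyl (the only ring size open to it) and E1cB dehydration of the tertiary aldolate gives the fully substituted dienoate irreversibly, while enol ether and bridgeheads are inert to methoxide.

Step 16
Reactants: 24 tetracyclic dienoate enol ether
Product: 25 bridge-carbon aldehyde (both epimers at the bridge carbon)
Conditions: 1 M HCl (aq), THF, rt
Reagents that add atoms: water, O
Why: Enol ether hydrolysis by C-protonation at the bridge carbon and loss of methanol from the hemiacetal; the epimer mixture is irrelevant because step 17 goes through the enolate.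

Step 17
Reactants: 25 bridge-carbon aldehyde; 16 formaldehyde
Product: 26 hydroxymethyl aldehyde (bridge carbon bearing CHO and CH2OH; CH2OH on the cycloheptene face)
Conditions: 37% aq. CH2O, K2CO3, THF–MeOH, 0 °C to rt
Reagents that add atoms: formaldehyde (16), C=O
Why: Crossed aldol (α-hydroxymethylation) of an α-branched aldehyde; formaldehyde should approach the enolate carbon from the cycloheptene face, where one flank is the hydrogen-free sp2 ring-fusion carbon, and not from the piperidine face with its two axial N–CH2 hydrogens, which places CH2OH as the spiro centre of the target requires.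

Step 18
Reactants: 26 hydroxymethyl aldehyde
Product: 27 triethylsilyl ether of 26
Conditions: Et3SiCl, imidazole, CH2Cl2, 0 °C
Reagents that add atoms: chlorotriethylsilane, CC[Si](Cl)(CC)CC
Why: Silylation of the primary alcohol; it blocks retro-aldol loss of formaldehyde under the basic olefination conditions.

Step 19
Reactants: 27 silyloxymethyl aldehyde; 28 diethyl (2-oxobutyl)phosphonate
Product: 29 (E)-enone (aldehyde carbon extended to CH=CH–C(=O)Et)
Conditions: Ba(OH)2 (activated), THF–H2O (40:1), rt
Reagents that add atoms: diethyl (2-oxobutyl)phosphonate (28), CCC(=O)CP(=O)(OCC)OCC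
Why: Horner–Wadsworth–Emmons olefination with a β-ketophosphonate under mild barium hydroxide conditions; the aldehyde has no α-hydrogen and cannot epimerise, and the E-enone is expected.

Step 20
Reactants: 29 (E)-enone
Product: 30 saturated ethyl ketone (chain CH2CH2C(=O)Et on the spiro carbon)
Conditions: [(Ph3P)CuH]6, H2O (2 equiv), benzene, rt
Reagents that add atoms: none
Why: Copper hydride conjugate reduction with Stryker's reagent; hydride adds only to the β-carbon of the ketone-activated disubstituted alkene, while the ester-conjugated diene is fully substituted at its β- and δ-carbons and should be left.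

Step 21
Reactants: 30 saturated ethyl ketone
Product: 32 target CNP0192143.3, via hydroxy ketone 31 (not isolated)
Conditions: 1 M HCl (aq), THF, rt; then NaHCO3
Reagents that add atoms: none
Why: Acid cleaves the primary triethylsilyl ether and the δ-hydroxy ketone closes to the six-membered lactol; under equilibrating conditions the lactol carbon should settle with axial OH (anomeric effect), equatorial ethyl and the quaternary bridgehead equatorial, which is the configuration of the target.

## Compound list

1 | 6-hydroxyindan-1-one | O=C1CCc2ccc(O)cc21 | starting material
2 | 6-(methoxymethoxy)indan-1-one | O=C1CCc2ccc(OCOC)cc21 | intermediate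
3 | (S)-6-(methoxymethoxy)indan-1-ol | O[C@H]1CCc2ccc(OCOC)cc21 | intermediate
4 | lithium (S)-7-lithio-6-(methoxymethoxy)indan-1-olate | [Li]O[C@H]1CCc2ccc(OCOC)c([Li])c21 | intermediate
5 | (S)-7-iodo-6-(methoxymethoxy)indan-1-ol | O[C@H]1CCc2ccc(OCOC)c(I)c21 | intermediate
6 | (S)-7-iodo-6-(methoxymethoxy)-1-(triisopropylsilyloxy)indane | CC(C)[Si](O[C@H]1CCc2ccc(OCOC)c(I)c21)(C(C)C)C(C)C | intermediate
7 | methyl acrylate | C=CC(=O)OC | starting material
8 | methyl (E)-3-[(1S)-6-(methoxymethoxy)-1-(triisopropylsilyloxy)indan-7-yl]acrylate | COC(=O)/C=C/c1c(OCOC)ccc2CC[C@H](O[Si](C(C)C)(C(C)C)C(C)C)c12 | intermediate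
9 | methyl 3-[(1S)-6-(methoxymethoxy)-1-(triisopropylsilyloxy)indan-7-yl]propanoate | COC(=O)CCc1c(OCOC)ccc2CC[C@H](O[Si](C(C)C)(C(C)C)C(C)C)c12 | intermediate
10 | methyl 3-[(1S)-6-hydroxy-1-(triisopropylsilyloxy)indan-7-yl]propanoate | COC(=O)CCc1c(O)ccc2CC[C@H](O[Si](C(C)C)(C(C)C)C(C)C)c12 | intermediate
11 | methyl 3-[(3S)-7a-methoxy-5-oxo-3-(triisopropylsilyloxy)-2,3,5,7a-tetrahydro-1H-inden-4-yl]propanoate, both 7a epimers | O=C1C=CC2(OC)CC[C@H](O[Si](C(C)C)(C(C)C)C(C)C)C2=C1CCC(=O)OC | intermediate
12 | methyl 3-[(3S)-8a-methoxy-5-oxo-3-(triisopropylsilyloxy)-6-(trimethylsilyl)-1,2,3,5,6,8a-hexahydroazulen-4-yl]propanoate, epimer mixture | O=C1C([Si](C)(C)C)C=CC2(OC)CC[C@H](O[Si](C(C)C)(C(C)C)C(C)C)C2=C1CCC(=O)OC | intermediate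
13 | methyl 3-[(3S)-8a-methoxy-5-oxo-3-(triisopropylsilyloxy)-1,2,3,5,6,8a-hexahydroazulen-4-yl]propanoate, epimer mixture | O=C1CC=CC2(OC)CC[C@H](O[Si](C(C)C)(C(C)C)C(C)C)C2=C1CCC(=O)OC | intermediate
14 | methyl 3-[(3S)-5-oxo-3-(triisopropylsilyloxy)-1,2,3,5-tetrahydroazulen-4-yl]propanoate (tropone) | O=C1C=CC=C2CC[C@H](O[Si](C(C)C)(C(C)C)C(C)C)C2=C1CCC(=O)OC | intermediate
15 | sarcosine | CNCC(=O)O | starting material
16 | formaldehyde (as paraformaldehyde or formalin) | C=O | starting material
17 | N-methyl azomethine ylide | C[N+](=C)[CH2-] | intermediate
18 | [6+3] adduct: 8-methyl-8-azabicyclo[4.3.1]deca-2,4-dien-10-one fused at C4=C5 to the (S)-triisopropylsilyloxy cyclopentene, propanoate arm on C6, C1 (R), C6 (S), N-bridge anti to the silyloxy group | O=C2[C@@H]1C=CC3=C([C@@H](O[Si](C(C)C)(C(C)C)C(C)C)CC3)[C@@]2(CCC(=O)OC)CN(C)C1 | intermediate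
19 | 2,3-dihydro derivative of 18 (dec-4-en-10-one; C1 (R), C6 (S), carbinol (S)) | O=C2[C@@H]1CCC3=C([C@@H](O[Si](C(C)C)(C(C)C)C(C)C)CC3)[C@@]2(CCC(=O)OC)CN(C)C1 | intermediate
20 | 10-(methoxymethylene) enol ether of 19, E/Z mixture | COC=C2[C@@H]1CCC3=C([C@@H](O[Si](C(C)C)(C(C)C)C(C)C)CC3)[C@@]2(CCC(=O)OC)CN(C)C1 | intermediate
21 | allylic alcohol from 20, carbinol (S) | COC=C2[C@@H]1CCC3=C([C@@H](O)CC3)[C@@]2(CCC(=O)OC)CN(C)C1 | intermediate
22 | cyclopentenone from 21 (enone at the ring-fusion alkene) | COC=C2[C@@H]1CCC3=C(C(=O)CC3)[C@@]2(CCC(=O)OC)CN(C)C1 | intermediate
23 | aldol adduct (tertiary β-hydroxy ester, mixture of isomers) | COC=C2[C@@H]1CCC3=C4C(O)(C(C(=O)OC)C[C@@]42CN(C)C1)CC3 | intermediate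
24 | tetracyclic dienoate with methoxymethylene group on the bridge carbon | COC=C2[C@@H]1CCC3=C4C(=C(C(=O)OC)C[C@@]42CN(C)C1)CC3 | intermediate
25 | tetracyclic dienoate aldehyde (CHO on the bridge carbon, both epimers) | O=CC2[C@@H]1CCC3=C4C(=C(C(=O)OC)C[C@@]42CN(C)C1)CC3 | intermediate
26 | hydroxymethyl aldehyde (bridge carbon with CHO and CH2OH, CH2OH over the cycloheptene bridge) | O=C[C@@]2(CO)[C@@H]1CCC3=C4C(=C(C(=O)OC)C[C@@]42CN(C)C1)CC3 | intermediate
27 | triethylsilyl ether of 26 | O=C[C@@]2(CO[Si](CC)(CC)CC)[C@@H]1CCC3=C4C(=C(C(=O)OC)C[C@@]42CN(C)C1)CC3 | intermediate
28 | diethyl (2-oxobutyl)phosphonate | CCC(=O)CP(=O)(OCC)OCC | starting material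
29 | (E)-enone (bridge carbon bearing CH=CH–C(=O)Et and CH2OSiEt3) | CCC(=O)/C=C/[C@@]2(CO[Si](CC)(CC)CC)[C@@H]1CCC3=C4C(=C(C(=O)OC)C[C@@]42CN(C)C1)CC3 | intermediate
30 | saturated ethyl ketone (bridge carbon bearing CH2CH2C(=O)Et and CH2OSiEt3) | CCC(=O)CC[C@@]2(CO[Si](CC)(CC)CC)[C@@H]1CCC3=C4C(=C(C(=O)OC)C[C@@]42CN(C)C1)CC3 | intermediate
31 | δ-hydroxy ketone (open form of the lactol) | CCC(=O)CC[C@@]2(CO)[C@@H]1CCC3=C4C(=C(C(=O)OC)C[C@@]42CN(C)C1)CC3 | intermediate
32 | CNP0192143.3: lactol carbon (R), spiro carbon (R), CH bridgehead (S), quaternary bridgehead (R) | CC[C@]1(O)CC[C@@]2(CO1)[C@@H]1CCC3=C4C(=C(C(=O)OC)C[C@@]42CN(C)C1)CC3 | target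

## Step count and uncertain steps

Total: 21 steps. Longest linear sequence: 21 steps (1 to 32); 7, 15, 16 and 28 enter as single building blocks.

**Step 10 (key step, proposed new method).** The most likely failure is loss of periselectivity: the ylide may add as an ordinary 1,3-dipole across the unsubstituted α,β-double bond ([3+2]), because that path avoids bond formation at the fully substituted α-carbon. O-closure, ylide self-condensation at reflux and a weak facial bias are further risks. The fallback uses known chemistry and runs from 14 to 18. Conjugate hydride delivery to the unsubstituted α-carbon with LiBH(s-Bu)3 at −78 °C (1,8-addition, α-protonation on work-up) should give methyl 3-[(3S)-5-oxo-3-(triisopropylsilyloxy)-1,2,3,4,5,6-hexahydroazulen-4-yl]propanoate F1. A double Mannich condensation of this ketone with methylamine hydrochloride and formaldehyde 16 in AcOH/MeOH then joins both α-carbons through CH2–N(CH3)–CH2. The bond at the arm-bearing carbon should again form anti to the silyloxy group, and the sequence returns to 18.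

**Step 9.** Migration of the arm-bearing vinyl carbon would give the regioisomeric tropone, and the diazoalkane may instead add as a dipole to the disubstituted enone. The fallback runs from 11 to 14. Dimethylsulfoxonium methylide (Me3S(O)I, NaH, DMSO) cyclopropanates the unhindered disubstituted enone to the bicyclo[4.1.0]heptenone F2. CF3CO2H then ionises the tertiary methyl ether beside the cyclopropane, the cyclopropylcarbinyl cation opens at the ring-fusion bond, and proton loss gives 14. The position of the inserted carbon is then fixed by which enone is cyclopropanated, not by a migration.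

**Step 12.** Carbonyl addition at a ketone flanked by a quaternary carbon may be slow, leaving the basic ylide to enolise the ester. The fallback runs from 19 to 20. Dimethylsulfonium methylide, a smaller nucleophile, gives the spiro-epoxide F3. BF3·OEt2 in excess (amine complexed) rearranges it by hydride shift to the aldehyde F4. HC(OMe)3 with camphorsulfonic acid gives the dimethyl acetal F5. Me3SiOTf with i-Pr2NEt removes one methoxy group and returns to enol ether 20.

**Step 17.** Facial selectivity at the bridge carbon may be low or reversed, and retro-aldol equilibration may erode it. If the selectivity is only low, the epimers are separated at 26 or 27. If the electrophile prefers the piperidine face, the roles of the two carbon substituents are exchanged, from 25 to 32. Base-catalysed Michael addition of 25 to pent-1-en-3-one brings the chain in from that face and gives the keto aldehyde F6, whose aldehyde carbon becomes the OCH2 carbon. NaBH(OAc)3 reduces the aldehyde in preference to the ethyl ketone and returns to hydroxy ketone 31, which closes to 32.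

**Step 19.** Olefination may be too slow at an aldehyde flanked by two fully substituted carbons, and base may cause desilylation followed by retro-aldol. The fallback runs from 27 to 29. The dibutylboron enolate of butan-2-one (Bu2BOTf, i-Pr2NEt, enolisation on the methyl side) is a more reactive nucleophile than the phosphonate anion and should give the β-hydroxy ketone F7. MsCl with Et3N gives the mesylate F8, and DBU eliminates it to enone 29.

## Further compounds

F1 | step 10 | methyl 3-[(3S)-5-oxo-3-(triisopropylsilyloxy)-1,2,3,4,5,6-hexahydroazulen-4-yl]propanoate (C4 epimers) | O=C1CC=CC2=C([C@@H](O[Si](C(C)C)(C(C)C)C(C)C)CC2)C1CCC(=O)OC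
F2 | step 9 | cyclopropanated dienone (bicyclo[4.1.0]heptenone from 11, CH2 across the disubstituted enone, isomer mixture) | O=C1C2CC2C3(OC)CC[C@H](O[Si](C(C)C)(C(C)C)C(C)C)C3=C1CCC(=O)OC
F3 | step 12 | spiro-epoxide at the bridge carbon of 19 (both epimers) | C5OC52[C@@H]1CCC3=C([C@@H](O[Si](C(C)C)(C(C)C)C(C)C)CC3)[C@@]2(CCC(=O)OC)CN(C)C1
F4 | step 12 | bridge-carbon aldehyde with silyl ether and propanoate arm (both epimers) | O=CC2[C@@H]1CCC3=C([C@@H](O[Si](C(C)C)(C(C)C)C(C)C)CC3)[C@@]2(CCC(=O)OC)CN(C)C1
F5 | step 12 | dimethyl acetal of F4 | COC(OC)C2[C@@H]1CCC3=C([C@@H](O[Si](C(C)C)(C(C)C)C(C)C)CC3)[C@@]2(CCC(=O)OC)CN(C)C1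
F6 | step 17 | keto aldehyde (bridge carbon bearing CHO and CH2CH2C(=O)Et, chain over the piperidine) | CCC(=O)CC[C@@]2(C=O)[C@@H]1CCC3=C4C(=C(C(=O)OC)C[C@@]42CN(C)C1)CC3
F7 | step 19 | β-hydroxy ketone from 27 and butan-2-one (carbinol epimers) | CCC(=O)CC(O)[C@@]2(CO[Si](CC)(CC)CC)[C@@H]1CCC3=C4C(=C(C(=O)OC)C[C@@]42CN(C)C1)CC3
F8 | step 19 | mesylate of F7 | CCC(=O)CC(OS(C)(=O)=O)[C@@]2(CO[Si](CC)(CC)CC)[C@@H]1CCC3=C4C(=C(C(=O)OC)C[C@@]42CN(C)C1)CC3
A1 | alternative 1 | tetracyclic enone with propanoate arm and spiro methyl ketal | CC[C@]1(OC)CC[C@@]2(CO1)[C@@H]1CCC3=C(C(=O)CC3)[C@@]2(CCC(=O)OC)CN(C)C1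
A2 | alternative 1 | spiro-ketal piperidine bearing a vinyl group and a 3-(triflyloxy)cyclopent-2-enon-2-yl group | CC[C@]1(OC)CC[C@@]2(CO1)[C@H](C=C)CN(C)C[C@]2(CCC(=O)OC)C1=C(OS(=O)(=O)C(F)(F)F)CCC1=O
A3 | alternative 2 | 8-methyl-8-azabicyclo[4.3.1]decane-3,10-dione with propanoate arm on the quaternary bridgehead | COC(=O)CC[C@@]12CN(C)C[C@@H](CCC(=O)C1)C2=O
A4 | alternative 2 | 4-[(N-allyl-N-methylamino)methyl]-4-(2-methoxycarbonylethyl)cyclopentane-1,3-dione | COC(=O)CC[C@]1(CC(=O)CC1=O)CN(C)CC=C
A5 | alternative 3 | azabicyclo[4.3.1]decanone fused to the cyclopentenone, propanoate arm | COC(=O)CC[C@@]12CN(C)C[C@@H](CCC3=C1C(=O)CC3)C2=O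
A6 | alternative 3 | azabicyclo[4.3.1]decenone bearing an acryloyl group on the cycloheptene carbon next to the quaternary bridgehead | COC(=O)CC[C@@]12CN(C)C[C@@H](CCC=C1C(=O)C=C)C2=O
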